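The amounts are the same in oak, elm, ash and larch: 0.015 M of substrate and 0.700 equiv of first nucleophile, the limiting reagent by charge. So your next run turns on how the substrate goes in, and at what temperature.

the same everywhere: gas 1.6 mM (held)
- green: substrate 0.015 M; first nucleophile 0.70 equiv; temperature −5 °C; run made earlier
- teal: substrate 0.010 M; first nucleophile 0.70 equiv; temperature 6 °C; run made earlier
- blue: substrate 0.022 M; first nucleophile 0.70 equiv; temperature −5 °C; run made earlier
- oak: substrate 0.015 M; first nucleophile 0.700 equiv; temperature 0 °C; everything together at the start; time 1.0 h
- elm: substrate 0.015 M (fed, over 40 min); first nucleophile 0.700 equiv; the addition at −20 °C, then warmed to 0 °C; the feed brings no volume worth counting; time 1.0 h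
- ash: substrate 0.015 M; first nucleophile 0.700 equiv; everything together at the start at −20 °C, warmed to 0 °C at 40 min; time 1.0 h
- larch: substrate 0.015 M (fed, over 40 min); first nucleophile 0.700 equiv; temperature 0 °C; all else is in the flask from the start; the feed brings no volume worth counting; time 1.0 h

| run | time / min | target / % |
|---|---|---|
| green | 5.00 | 6.8 |
| green | 12.0 | 13.0 |
| green | 25.0 | 20.7 |
| green | 60.0 | 26.3 |
| teal | 5.00 | 12.9 |
| teal | 12.0 | 18.4 |
| teal | 25.0 | 21.6 |
| teal | 40.0 | 21.3 |
| blue | 5.00 | 8.1 |
| blue | 12.0 | 15.1 |
| blue | 25.0 | 23.8 |
| blue | 40.0 | 28.4 |

(standard deviation of a reading: 0.5 percentage points)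

* the flask with the highest amount of target, in percent of the substrate charged ("all alike" if they lie within 1.5 percentage points) (oak / elm / ash / larch / all alike)
* final target, as a percentage of the substrate charged, in oak
* final target, as a percentage of the substrate charged, in elm
* final target, as a percentage of the substrate charged, in ash
* final target, as a percentage of the substrate charged, in larch

- at the start none of the gas is in solution

1. Read the rise of target. Take the last reading of a run as its plateau, and define the rise constant as ln(plateau/(plateau − reading))/time. At 12.0 min, green gives 0.0568 /min at −5 °C, and teal gives 0.166 /min at 6 °C. Both are readings and carry their scatter.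

2. Draw a straight line through ln(rise constant) against temperature. Teal also holds less substrate than green, 0.010 M against 0.015 M, so this line puts that difference on temperature as well, and it is an estimate. At 0 °C you get 0.0925 /min, a rise time of 10.8 min. Extended below the runs to −20 °C, the line gives 0.0132 /min, a rise time of 76.0 min.

3. Now multiply the feed time by the rise constant at the feeding temperature. Larch gives 3.70, and elm gives 0.526. Call this product the feed number.

4. Because elm's feed of 40 min is shorter than its rise time, I expect elm to follow ash. Because larch's feed is longer than its rise time, larch is the flask I expect to part from oak.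

5. Blue, with more substrate, stands higher than green at 25.0 min, 23.8 % against 20.7 %. So I do not expect target to follow conversion by itself: in these two runs, at one temperature, it goes with concentration too. My decision is to charge everything at the start, as in oak, and to run larch once as a test.

6. The forecast also names oak, with 27.4 % there, 24.4 % in elm, 25.1 % in ash and 26.4 % in larch, holding that “Yield then depends only on conversion”. I expect a wider gap between larch and oak, though I put no number on it.

7. The flask gives oak as the highest at 27.5 %, with elm at 22.3 %, ash at 23.8 % and larch at 16.0 %.

    substrate → intermediate (k = 0.0520 /min, Ea = 78.0 kJ/mol)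
    first nucleophile + intermediate → target (k = 230 /M/min, Ea = 51.0 kJ/mol)
    second nucleophile + intermediate → other capture product (k = 630 /M/min, Ea = 43.0 kJ/mol)
    intermediate → solvolysis product (k = 2.00 /min, Ea = 69.0 kJ/mol)
    2 second nucleophile → self-condensation product (k = 36.0 /M/min, Ea = 58.0 kJ/mol)
    gas ⇌ second nucleophile, rate k6*(csat - [second nucleophile]) (kL = 0.160 /min)
    first nucleophile → decomposed reagent (k = 0.0350 /min, Ea = 73.0 kJ/mol)
    (constants at 0 °C)

Larch, with feed number 3.70, stands 12 percentage points below oak, and at 1.00 h it holds 0.00758 M of decomposed reagent against 0.00587 M in oak. Elm, with feed number 0.526, stands 1.5 points below ash, and at the end of its feed, at 0.667 h, elm still holds 93.4 % of the charged substrate as substrate.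

The runs come from a simulation for an exercise, noise included.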